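The chemist can count these flasks on paper before integrating anything.

| flask | starting complex | incoming ligand | temperature | remark | time |
|---|---|---|---|---|---|
| spring | 0.015 M | 0.055 M (in portions, 2) | 25 °C | run made earlier; portions every 30 min |  |
| winter | 0.066 M | 0.055 M (in portions, 2) | 40 °C | run made earlier; portions every 30 min |  |
| east | 0.012 M | 0.0550 M | 40 °C | everything together at the start | 1.0 h |
| west | 0.050 M | 0.0550 M (in portions, 2) | 40 °C | the portions of incoming ligand follow each other after 30 min, the first at the start | 1.0 h |

| run | time / min | complex with two exchanged / % |
|---|---|---|
| spring | 15.0 | 2.1 |
| spring | 40.0 | 16.1 |
| spring | 80.0 | 40.5 |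
| spring | 120 | 47.8 |
| winter | 15.0 | 3.8 |
| winter | 30.0 | 7.4 |
| winter | 50.0 | 19.7 |
| winter | 60.0 | 19.0 |

(each reading ± 1 percentage point)

- the numbers in the tables scatter with a standard deviation of 1 percentage point
- reactions considered so far: 2 incoming ligand -> self-condensation product; complex with two exchanged + incoming ligand -> leaving ligand + complex with three exchanged; starting complex + incoming ligand -> leaving ligand + complex with one exchanged; complex with three exchanged + incoming ligand -> leaving ligand + complex with four exchanged; complex with one exchanged + incoming ligand -> leaving ligand + complex with two exchanged

- which of the two ends with the higher amount of complex with two exchanged, in percent of the starting complex charged ("neither" if they lie within 2 percentage points) (east / west / neither)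
- complex with two exchanged at the end, in percent of the starting complex charged, east
- complex with two exchanged at the end, in percent of the starting complex charged, west

Read the ligand column against the complex column. For west you get 1.10 ligand per complex; call this ligand charged per complex charged the exchange allowance x, a limiting-reagent count. Now follow one molecule of starting complex. Suppose ligand lands on the complexes at random, x landings per complex on average, and count every complex landed on at least twice as complex with two exchanged. This count is rough and meant for x below 2: a complex held at two exchanged takes up no more ligand, so the mean number of exchanges in this count cannot pass 2. The molecule's chance of being counted so is then 1 − (1 + x)·exp(−x), once the ligand has reacted.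

Test this on the rows above. Winter has x = 0.833, which gives 20.3%, and its last readings are 19.7% and 19.0%, so the rule holds there within the scatter. Spring has x = 3.67, which gives 88.1%, but it reads 47.8% at its last point, so the rule does not stretch that far.

My own reckoning follows from this. West, at its x, should end just under 30.1%. East, at x = 4.58, belongs with spring, near that last reading.

The forecast says east, with 45% for east and 25% for west: “East should end well ahead of west.” Its west figure lies below mine.

The simulation gives east, with 50.4% for east and 26.2% for west.

    2 incoming ligand → self-condensation product (k = 0.0540 M⁻¹ min⁻¹, Ea = 76.0 kJ mol⁻¹)
    complex with two exchanged + incoming ligand → leaving ligand + complex with three exchanged (k = 0.470 M⁻¹ min⁻¹, Ea = 49.0 kJ mol⁻¹)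
    starting complex + incoming ligand → leaving ligand + complex with one exchanged (k = 1.40 M⁻¹ min⁻¹, Ea = 49.0 kJ mol⁻¹)
    complex with three exchanged + incoming ligand → leaving ligand + complex with four exchanged (k = 1.50 M⁻¹ min⁻¹, Ea = 49.0 kJ mol⁻¹)
    complex with one exchanged + incoming ligand → leaving ligand + complex with two exchanged (k = 1.60 M⁻¹ min⁻¹, Ea = 44.0 kJ mol⁻¹)
    (constants at 40 °C)

West still holds 7.9% of its ligand at 1.00 h, so its spent allowance is 1.01, and the rule then gives 26.8%. The neighbouring flask is east with 0.048 M of starting complex, so its x is 1.15, beside west's. With 2.4% of its ligand left, its spent allowance is 1.12, and the rule gives 30.8%. That flask ends at 29.0% of complex with two exchanged, and complex with one exchanged holds most, 33.8%.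

All runs stem from a simulated flask for an exercise; scatter was added.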